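**Retrosynthetic overview**
1. Target 31 ⇒ sulfone 30 (Na/Hg removes a PhSO2 activating group on C2) ⇒ Negishi C9–C11 union of decalin enol triflate 28 with homoallylic iodide 17, which already carries the side-chain ring and the E alkene.
2. 28 ⇒ enone 26 ⇒ key step: iron-hydride (HAT)-initiated 6-endo radical cyclisation of 25 that closes ring A through the C3–C4 bond; 25 ⇒ (R)-carvone by two α′-alkylations (C10 set anti to the isopropenyl group).
3. Enabling feature: in ring A (C1–C5, C10) the gem-dimethyl carbon C4 sits on the ring-fusion CH (C5), trans to C1 on the quaternary C10. C5–C4(CH3)=CH2 is the isopropenyl group of carvone, so H• transfer to its CH2 makes the second methyl and a tertiary C4 radical, while C1–C3 enter as a 2-sulfonylallyl acceptor on C10.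
4. 17 ⇒ alkyne 13 (Zr-catalysed carboalumination/oxirane) ⇒ Cu-catalysed asymmetric conjugate addition to 4,4-dimethylcyclohexenone, then shift of C=O to the neighbouring C=CH2 (Mannich methylenation, Luche reduction, Pd/formate).
5. Ring order: the side-chain ring (from 4) and ring B (from carvone) are bought; ring A is the only ring closed in the route, in step 14.

Key step: step 14

Remark (numbering): terpenoid numbering is used for the decalin and its carvone precursors: ring A = C1–C5, C10; ring B = C5–C10; C4 bears the two methyls, C10 the angular methyl, C8=C9 is the tetrasubstituted alkene, C9 carries the side chain (C11 onward).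
Remark (mixtures): centres made without control and destroyed later (aminomethyl carbon of 7/8, carbinol carbon of 10/11, C10 of 20, sulfonyl-bearing C2 of 26–30) are carried as epimer mixtures and left unspecified in the SMILES.
Remark (assumption): the (S,R,R)-phosphoramidite is taken to address the same enone face of 4 as it does in 2-cyclohexenone, where it gives (S)-3-alkylcyclohexanones; with C4 quaternary this is 3R in 5 and 6.
Remark (zinc reagent): in the mixed diorganozinc 3 the (trimethylsilyl)methyl group is taken to be a non-transferable ligand on zinc and on copper, so that only the silylbutynyl group is delivered in step 2.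

Step 1
Reactants: 1 (4-bromobut-1-yn-1-yl)trimethylsilane
Product: 3 [4-(trimethylsilyl)but-3-yn-1-yl][(trimethylsilyl)methyl]zinc, via alkylzinc bromide 2 (not isolated)
Conditions: Zn dust (activated with BrCH2CH2Br and TMSCl), LiCl, THF, 50 °C; Me3SiCH2Li (1.0 equiv, pentane), −78 °C to rt; evaporate, take up in toluene, filter off lithium salts; used as toluene solution
Reagents that add atoms: zinc, [Zn]; (trimethylsilyl)methyllithium, [Li]C[Si](C)(C)C
Why: Direct zinc insertion into the primary alkyl bromide in the presence of LiCl gives the alkylzinc bromide, and metathesis with (trimethylsilyl)methyllithium is the standard way to a mixed diorganozinc carrying one transferable alkyl group and one non-transferable α-silylmethyl group; the solvent switch removes the lithium halides that would lower the selectivity of the copper-catalysed addition, the silyl-capped alkyne is inert and no stereocentre is involved.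

Step 2
Reactants: 4 4,4-dimethylcyclohex-2-en-1-one; 3 [4-(trimethylsilyl)but-3-yn-1-yl][(trimethylsilyl)methyl]zinc
Product: 6 trimethyl({(3R)-4,4-dimethyl-3-[4-(trimethylsilyl)but-3-yn-1-yl]cyclohex-1-en-1-yl}oxy)silane, via zinc enolate 5 (not isolated)
Conditions: Cu(OTf)2 (2 mol%), (S,R,R)-phosphoramidite from (S)-BINOL and bis[(R)-1-phenylethyl]amine (4 mol%), 3 (1.3 equiv), toluene, −30 °C; then TMSOTf, −30 to 0 °C
Reagents that add atoms: trimethylsilyl trifluoromethanesulfonate, C[Si](C)(C)OS(=O)(=O)C(F)(F)F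
Why: Copper/phosphoramidite-catalysed asymmetric conjugate addition of a diorganozinc, for which this enone is a standard substrate, should set C3 (the later side-chain ring stereocentre) as R by ligand control of the enone face; the mixed reagent should pass only the silylbutynyl group to copper while the (trimethylsilyl)methyl group stays on the zinc enolate, and O-silylation of that enolate fixes the C1=C2 enolate regiochemistry for step 3.

Step 3
Reactants: 6 trimethyl({(3R)-4,4-dimethyl-3-[4-(trimethylsilyl)but-3-yn-1-yl]cyclohex-1-en-1-yl}oxy)silane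
Product: 9 (3S)-4,4-dimethyl-2-methylidene-3-[4-(trimethylsilyl)but-3-yn-1-yl]cyclohexan-1-one, via Mannich base 7 (not isolated), via methiodide 8 (not isolated)
Conditions: Me2N=CH2+ I− (Eschenmoser's salt), CH2Cl2, 0 °C to rt; MeI, rt; DBU, 0 °C
Reagents that add atoms: N,N-dimethylmethaniminium iodide (Eschenmoser's salt), C=[N+](C)C.[I-]
Why: Mannich reaction of the silyl enol ether puts the one-carbon unit on C2 only, and quaternisation with Hofmann-type elimination of trimethylamine should give the exocyclic enone; the C3–H is not acidic in this cross-conjugated system, so the centre is kept (its descriptor becomes S only through a priority change).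

Step 4
Reactants: 9 (3S)-4,4-dimethyl-2-methylidene-3-[4-(trimethylsilyl)but-3-yn-1-yl]cyclohexan-1-one
Product: 10 (3S)-4,4-dimethyl-2-methylidene-3-[4-(trimethylsilyl)but-3-yn-1-yl]cyclohexan-1-ol (C1 epimers)
Conditions: NaBH4, CeCl3·7H2O, MeOH, −78 °C
Reagents that add atoms: none
Why: Luche reduction should give clean 1,2-reduction of the reactive α-methylene ketone without conjugate reduction; the new carbinol centre is uncontrolled and is removed in step 6.

Step 5
Reactants: 10 (3S)-4,4-dimethyl-2-methylidene-3-[4-(trimethylsilyl)but-3-yn-1-yl]cyclohexan-1-ol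
Product: 11 (3S)-4,4-dimethyl-2-methylidene-3-[4-(trimethylsilyl)but-3-yn-1-yl]cyclohexyl methyl carbonate (C1 epimers)
Conditions: ClCO2Me, pyridine, CH2Cl2, 0 °C
Reagents that add atoms: methyl chloroformate, COC(=O)Cl
Why: Simple O-acylation of the secondary allylic alcohol gives the allylic carbonate needed as the leaving group for Pd(0) ionisation.

Step 6
Reactants: 11 (3S)-4,4-dimethyl-2-methylidene-3-[4-(trimethylsilyl)but-3-yn-1-yl]cyclohexyl methyl carbonate
Product: 12 {4-[(1S)-2,2-dimethyl-6-methylidenecyclohexyl]but-1-yn-1-yl}trimethylsilane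
Conditions: Pd(acac)2 (5 mol%), n-Bu3P (5 mol%), HCO2H, Et3N, THF, rt to 40 °C
Reagents that add atoms: none
Why: Palladium-catalysed formate hydrogenolysis of the allylic carbonate (Tsuji–Trost-type ionisation, then decarboxylation of formate to Pd–H) delivers hydride to the more substituted ring terminus of the 2-substituted π-allyl, which should give the exocyclic methylene isomer and turn the former carbonyl carbon into CH2; the neighbouring C–H stereocentre is outside the allyl system and is kept.

Step 7
Reactants: 12 {4-[(1S)-2,2-dimethyl-6-methylidenecyclohexyl]but-1-yn-1-yl}trimethylsilane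
Product: 13 (2S)-2-(but-3-yn-1-yl)-1,1-dimethyl-3-methylidenecyclohexane
Conditions: K2CO3 (cat.), MeOH, rt
Reagents that add atoms: none
Why: Base-catalysed methanolysis of the C(sp)–Si bond frees the terminal alkyne and nothing else in the hydrocarbon reacts.

Step 8
Reactants: 13 (2S)-2-(but-3-yn-1-yl)-1,1-dimethyl-3-methylidenecyclohexane
Product: 16 (3E)-6-[(1S)-2,2-dimethyl-6-methylidenecyclohexyl]-4-methylhex-3-en-1-ol, via alkenylalane 14 (not isolated), via lithium alanate 15 (not isolated)
Conditions: Me3Al (2.5 equiv), Cp2ZrCl2 (25 mol%), CH2Cl2, 0 °C to rt; evaporate, hexane; n-BuLi, 0 °C; oxirane, THF, −30 °C to rt; aq. Rochelle salt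
Reagents that add atoms: trimethylaluminium, C[Al](C)C; oxirane, C1CO1
Why: Negishi zirconium-catalysed carboalumination adds Me–Al syn with Al at the terminus, which fixes the E trisubstituted alkene, and the derived alkenylalanate opens oxirane with retention of geometry; the 1,1-disubstituted exocyclic alkene does not undergo carboalumination.

Step 9
Reactants: 16 (3E)-6-[(1S)-2,2-dimethyl-6-methylidenecyclohexyl]-4-methylhex-3-en-1-ol
Product: 17 (2S)-2-[(3E)-6-iodo-3-methylhex-3-en-1-yl]-1,1-dimethyl-3-methylidenecyclohexane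
Conditions: I2, PPh3, imidazole, CH2Cl2, 0 °C
Reagents that add atoms: iodine, II
Why: Appel-type iodination converts the primary alcohol to the iodide by SN2 under buffered conditions that leave the acid-sensitive exocyclic alkene alone.

Step 10
Reactants: 18 (R)-(−)-carvone, (5R)-2-methyl-5-(prop-1-en-2-yl)cyclohex-2-en-1-one
Product: 20 (5R)-2,6-dimethyl-5-(prop-1-en-2-yl)cyclohex-2-en-1-one (6-methylcarvone; C6 epimers), via lithium dienolate 19 (not isolated)
Conditions: LDA, THF, −78 °C; MeI, −78 to 0 °C
Reagents that add atoms: iodomethane, CI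
Why: LDA removes the α′-proton of the cross-conjugated enone kinetically and the dienolate is C-methylated (enolate alkylation); the configuration of the new centre does not matter because it is re-enolised in step 13.

Step 11
Reactants: 21 phenyl vinyl sulfone, (ethenesulfonyl)benzene
Product: 22 2-(phenylsulfonyl)prop-2-en-1-ol
Conditions: 37% aq. CH2O, DABCO (1 equiv), THF, rt
Reagents that add atoms: formaldehyde, C=O
Why: Morita–Baylis–Hillman hydroxymethylation: DABCO adds reversibly to the vinyl sulfone, the α-sulfonyl carbanion adds to formaldehyde and DABCO is eliminated.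

Step 12
Reactants: 22 2-(phenylsulfonyl)prop-2-en-1-ol
Product: 23 [(3-bromoprop-1-en-2-yl)sulfonyl]benzene
Conditions: PBr3 (0.4 equiv), Et2O, 0 °C
Reagents that add atoms: phosphorus tribromide, BrP(Br)Br
Why: Standard conversion of a primary allylic alcohol to the bromide with PBr3; direct and allylic substitution give the same product in this allyl system.

Step 13
Reactants: 20 (5R)-2,6-dimethyl-5-(prop-1-en-2-yl)cyclohex-2-en-1-one; 23 [(3-bromoprop-1-en-2-yl)sulfonyl]benzene
Product: 25 (5S,6S)-2,6-dimethyl-6-[2-(phenylsulfonyl)prop-2-en-1-yl]-5-(prop-1-en-2-yl)cyclohex-2-en-1-one, via lithium dienolate 24 (not isolated)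
Conditions: LDA, THF, −78 °C; DMPU; inverse addition to 23 (1.5 equiv), −78 to −30 °C
Reagents that add atoms: none
Why: Enolate alkylation with the highly reactive 2-sulfonylallyl bromide (SN2 or conjugate addition–elimination, same product) creates the quaternary C10; the electrophile should enter anti to the isopropenyl group on C5, which sits pseudo-axial to avoid A(1,2) strain with the enolate methyl, so the methyl ends cis and the three-carbon arm trans to the isopropenyl group, as the trans ring fusion requires.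

Step 14
Reactants: 25 (5S,6S)-2,6-dimethyl-6-[2-(phenylsulfonyl)prop-2-en-1-yl]-5-(prop-1-en-2-yl)cyclohex-2-en-1-one
Product: 26 (4aS,8aS)-2,5,5,8a-tetramethyl-7-(phenylsulfonyl)-4a,5,6,7,8,8a-hexahydronaphthalen-1(4H)-one (C7 epimers)
Conditions: Fe(acac)3 (30 mol%), PhSiH3 (2.5 equiv), EtOH/(CH2OH)2 5:1, 0.02 M, 60 °C
Reagents that add atoms: none
Why: Fe(acac)3 and PhSiH3 form an iron hydride that transfers H• to the terminal CH2 of the electron-rich isopropenyl group (Markovnikov), which turns that carbon into the second methyl on C4 and leaves a nucleophilic tertiary C4 radical; this adds to the terminal CH2 (C3) of the 2-(phenylsulfonyl)allyl arm on C10, and the α-sulfonyl C2 radical is reduced by Fe(II) and protonated by ethanol, returning Fe(III). The closest known reaction type is the iron-hydride (HAT-initiated) reductive coupling of an unactivated donor alkene with a vinyl sulfone acceptor, used intramolecularly as a Giese cyclisation to a quaternary carbon. Ring A (C1–C5, C10) closes by C3–C4 bond formation in the 6-endo-trig mode through a chair transition state in which both tethers stay equatorial on ring B. No ring-fusion centre is made here: C5 (from carvone) and C10 (step 13) are untouched and already trans, C4 becomes a non-stereogenic quaternary carbon, and the only new centre, the sulfonyl-bearing C2, forms without control and is erased in step 17. The step needs H-atom transfer to the isopropenyl group and not to the electron-poor vinyl sulfone or the conjugated enone (secured by the polarity of the hydride transfer), and 6-endo and not 5-exo closure (secured by placing the sulfonyl group on the internal alkene carbon, so the polarity-matched and less hindered site is the terminal one).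

Step 15
Reactants: 26 (4aS,8aS)-2,5,5,8a-tetramethyl-7-(phenylsulfonyl)-4a,5,6,7,8,8a-hexahydronaphthalen-1(4H)-one
Product: 28 (4aS,8aS)-2,5,5,8a-tetramethyl-7-(phenylsulfonyl)-3,4,4a,5,6,7,8,8a-octahydronaphthalen-1-yl trifluoromethanesulfonate, via lithium enolate 27 (not isolated)
Conditions: L-Selectride, THF, −78 °C; PhNTf2, −78 °C to rt
Reagents that add atoms: N-phenylbis(trifluoromethanesulfonimide), O=S(=O)(N(c1ccccc1)S(=O)(=O)C(F)(F)F)C(F)(F)F
Why: L-Selectride reduces the β-unsubstituted enone by conjugate hydride addition at C7 and the only possible enolate (C10 is quaternary) is O-triflated, which fixes the C8=C9 double bond of the target as the tetrasubstituted enol triflate.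

Step 16
Reactants: 17 (2S)-2-[(3E)-6-iodo-3-methylhex-3-en-1-yl]-1,1-dimethyl-3-methylidenecyclohexane; 28 (4aS,8aS)-2,5,5,8a-tetramethyl-7-(phenylsulfonyl)-3,4,4a,5,6,7,8,8a-octahydronaphthalen-1-yl trifluoromethanesulfonate
Product: 30 (4aS,8aS)-5-{(3E)-6-[(1S)-2,2-dimethyl-6-methylidenecyclohexyl]-4-methylhex-3-en-1-yl}-1,1,4a,6-tetramethyl-3-(phenylsulfonyl)-1,2,3,4,4a,7,8,8a-octahydronaphthalene (C3 epimers), via alkylzinc iodide 29 (not isolated)
Conditions: 17, Zn dust (activated), LiCl, THF, 40 °C; then 28, PdCl2(dppf) (5 mol%), THF/NMP, 50 °C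
Reagents that add atoms: none
Why: Zinc insertion into the primary iodide and Negishi C(sp3)–C(sp2) coupling with the alkenyl triflate should join C11 to C9 with the C8=C9 position and the E alkene retained; the alkyl sulfone, the exocyclic alkene and the stereocentres are inert to the organozinc.

Step 17
Reactants: 30 (4aS,8aS)-5-{(3E)-6-[(1S)-2,2-dimethyl-6-methylidenecyclohexyl]-4-methylhex-3-en-1-yl}-1,1,4a,6-tetramethyl-3-(phenylsulfonyl)-1,2,3,4,4a,7,8,8a-octahydronaphthalene
Product: 31 (4aS,8aS)-5-{(3E)-6-[(1S)-2,2-dimethyl-6-methylidenecyclohexyl]-4-methylhex-3-en-1-yl}-1,1,4a,6-tetramethyl-1,2,3,4,4a,7,8,8a-octahydronaphthalene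
Conditions: 6% Na(Hg), Na2HPO4, MeOH/THF, −20 °C to rt
Reagents that add atoms: none
Why: Reductive desulfonylation with sodium amalgam (electron transfer to the aryl sulfone, C–S cleavage, protonation) removes the activating group, erases the uncontrolled C2 centre and should leave the three isolated alkenes untouched.

**Compound list**
1 | (4-bromobut-1-yn-1-yl)trimethylsilane | C[Si](C)(C)C#CCCBr | starting material
2 | [4-(trimethylsilyl)but-3-yn-1-yl]zinc bromide | C[Si](C)(C)C#CCC[Zn]Br | intermediate
3 | [4-(trimethylsilyl)but-3-yn-1-yl][(trimethylsilyl)methyl]zinc | C[Si](C)(C)C#CCC[Zn]C[Si](C)(C)C | intermediate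
4 | 4,4-dimethylcyclohex-2-en-1-one | CC1(C)CCC(=O)C=C1 | starting material
5 | ({(3R)-4,4-dimethyl-3-[4-(trimethylsilyl)but-3-yn-1-yl]cyclohex-1-en-1-yl}oxy)[(trimethylsilyl)methyl]zinc | C1=C(O[Zn]C[Si](C)(C)C)CCC(C)(C)[C@@H]1CCC#C[Si](C)(C)C | intermediate
6 | trimethyl({(3R)-4,4-dimethyl-3-[4-(trimethylsilyl)but-3-yn-1-yl]cyclohex-1-en-1-yl}oxy)silane | C1=C(O[Si](C)(C)C)CCC(C)(C)[C@@H]1CCC#C[Si](C)(C)C | intermediate
7 | (3R)-2-[(dimethylamino)methyl]-4,4-dimethyl-3-[4-(trimethylsilyl)but-3-yn-1-yl]cyclohexan-1-one (C2 epimers) | CN(C)CC1C(=O)CCC(C)(C)[C@@H]1CCC#C[Si](C)(C)C | intermediate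
8 | {[(2R)-3,3-dimethyl-6-oxo-2-[4-(trimethylsilyl)but-3-yn-1-yl]cyclohexyl]methyl}trimethylazanium iodide (C1 epimers) | C[N+](C)(C)CC1C(=O)CCC(C)(C)[C@@H]1CCC#C[Si](C)(C)C.[I-] | intermediate
9 | (3S)-4,4-dimethyl-2-methylidene-3-[4-(trimethylsilyl)but-3-yn-1-yl]cyclohexan-1-one | C=C1C(=O)CCC(C)(C)[C@@H]1CCC#C[Si](C)(C)C | intermediate
10 | (3S)-4,4-dimethyl-2-methylidene-3-[4-(trimethylsilyl)but-3-yn-1-yl]cyclohexan-1-ol (C1 epimers) | C=C1C(O)CCC(C)(C)[C@@H]1CCC#C[Si](C)(C)C | intermediate
11 | (3S)-4,4-dimethyl-2-methylidene-3-[4-(trimethylsilyl)but-3-yn-1-yl]cyclohexyl methyl carbonate (C1 epimers) | C=C1C(OC(=O)OC)CCC(C)(C)[C@@H]1CCC#C[Si](C)(C)C | intermediate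
12 | {4-[(1S)-2,2-dimethyl-6-methylidenecyclohexyl]but-1-yn-1-yl}trimethylsilane | C=C1CCCC(C)(C)[C@@H]1CCC#C[Si](C)(C)C | intermediate
13 | (2S)-2-(but-3-yn-1-yl)-1,1-dimethyl-3-methylidenecyclohexane | C=C1CCCC(C)(C)[C@@H]1CCC#C | intermediate
14 | {(1E)-4-[(1S)-2,2-dimethyl-6-methylidenecyclohexyl]-2-methylbut-1-en-1-yl}dimethylalumane | C=C1CCCC(C)(C)[C@@H]1CC/C(C)=C/[Al](C)C | intermediate
15 | lithium butyl{(1E)-4-[(1S)-2,2-dimethyl-6-methylidenecyclohexyl]-2-methylbut-1-en-1-yl}dimethylaluminate | [Li+].C=C1CCCC(C)(C)[C@@H]1CC/C(C)=C/[Al-](C)(C)CCCC | intermediate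
16 | (3E)-6-[(1S)-2,2-dimethyl-6-methylidenecyclohexyl]-4-methylhex-3-en-1-ol | C=C1CCCC(C)(C)[C@@H]1CC/C(C)=C/CCO | intermediate
17 | (2S)-2-[(3E)-6-iodo-3-methylhex-3-en-1-yl]-1,1-dimethyl-3-methylidenecyclohexane | C=C1CCCC(C)(C)[C@@H]1CC/C(C)=C/CCI | intermediate
18 | (R)-(−)-carvone, (5R)-2-methyl-5-(prop-1-en-2-yl)cyclohex-2-en-1-one | O=C1C(C)=CC[C@@H](C(C)=C)C1 | starting material
19 | lithium (3R)-6-methyl-3-(prop-1-en-2-yl)cyclohexa-1,5-dien-1-olate | [Li]OC1=C[C@H](C(C)=C)CC=C1C | intermediate
20 | (5R)-2,6-dimethyl-5-(prop-1-en-2-yl)cyclohex-2-en-1-one (6-methylcarvone; C6 epimers) | O=C1C(C)=CC[C@@H](C(C)=C)C1C | intermediate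
21 | phenyl vinyl sulfone, (ethenesulfonyl)benzene | C=CS(=O)(=O)c1ccccc1 | starting material
22 | 2-(phenylsulfonyl)prop-2-en-1-ol | C=C(CO)S(=O)(=O)c1ccccc1 | intermediate
23 | [(3-bromoprop-1-en-2-yl)sulfonyl]benzene | C=C(CBr)S(=O)(=O)c1ccccc1 | intermediate
24 | lithium (3S)-2,6-dimethyl-3-(prop-1-en-2-yl)cyclohexa-1,5-dien-1-olate | [Li]OC1=C(C)[C@H](C(C)=C)CC=C1C | intermediate
25 | (5S,6S)-2,6-dimethyl-6-[2-(phenylsulfonyl)prop-2-en-1-yl]-5-(prop-1-en-2-yl)cyclohex-2-en-1-one | O=C1C(C)=CC[C@@H](C(C)=C)[C@]1(C)CC(=C)S(=O)(=O)c2ccccc2 | intermediate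
26 | (4aS,8aS)-2,5,5,8a-tetramethyl-7-(phenylsulfonyl)-4a,5,6,7,8,8a-hexahydronaphthalen-1(4H)-one (C7 epimers) | O=C1C(C)=CC[C@H]2C(C)(C)CC(S(=O)(=O)c3ccccc3)C[C@]12C | intermediate
27 | lithium (4aS,8aS)-2,5,5,8a-tetramethyl-7-(phenylsulfonyl)-3,4,4a,5,6,7,8,8a-octahydronaphthalen-1-olate | [Li]OC1=C(C)CC[C@H]2C(C)(C)CC(S(=O)(=O)c3ccccc3)C[C@]12C | intermediate
28 | (4aS,8aS)-2,5,5,8a-tetramethyl-7-(phenylsulfonyl)-3,4,4a,5,6,7,8,8a-octahydronaphthalen-1-yl trifluoromethanesulfonate | FC(F)(F)S(=O)(=O)OC1=C(C)CC[C@H]2C(C)(C)CC(S(=O)(=O)c3ccccc3)C[C@]12C | intermediate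
29 | {(3E)-6-[(1S)-2,2-dimethyl-6-methylidenecyclohexyl]-4-methylhex-3-en-1-yl}(iodo)zinc | C=C1CCCC(C)(C)[C@@H]1CC/C(C)=C/CC[Zn]I | intermediate
30 | (4aS,8aS)-5-{(3E)-6-[(1S)-2,2-dimethyl-6-methylidenecyclohexyl]-4-methylhex-3-en-1-yl}-1,1,4a,6-tetramethyl-3-(phenylsulfonyl)-1,2,3,4,4a,7,8,8a-octahydronaphthalene (C3 epimers) | C=C1CCCC(C)(C)[C@@H]1CC/C(C)=C/CCC1=C(C)CC[C@H]2C(C)(C)CC(S(=O)(=O)c3ccccc3)C[C@]12C | intermediate
31 | (4aS,8aS)-5-{(3E)-6-[(1S)-2,2-dimethyl-6-methylidenecyclohexyl]-4-methylhex-3-en-1-yl}-1,1,4a,6-tetramethyl-1,2,3,4,4a,7,8,8a-octahydronaphthalene | C=C1CCCC(C)(C)[C@@H]1CC/C(C)=C/CCC1=C(C)CC[C@H]2C(C)(C)CCC[C@]12C | target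

Total step count: 17. Longest linear sequence: 11 steps (steps 1–9, 16, 17); the carvone branch to 28 is 4 steps (10, 13, 14, 15), with 23 supplied by steps 11–12.

**Steps most likely to fail**

Step 14 (key step). The tertiary C4 radical may be quenched by hydrogen transfer before it cyclises (net hydrogenation of the isopropenyl group), or the iron hydride may attack the enone or the vinyl sulfone instead of the isopropenyl group. The fallback makes the same radical without a metal hydride in solution and sets out from 25. HBr in AcOH at 0 °C should add in the Markovnikov sense to the isopropenyl group only and give the tertiary bromide (5R,6S)-5-(2-bromopropan-2-yl)-2,6-dimethyl-6-[2-(phenylsulfonyl)prop-2-en-1-yl]cyclohex-2-en-1-one F1. Slow addition of Bu3SnH with AIBN in benzene at 80 °C should then generate the C4 radical by bromine-atom abstraction at low stannane concentration, and the same 6-endo Giese closure should return the route at 26.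

Step 16. Transmetalation and reductive elimination at the tetrasubstituted alkenylpalladium next to the quaternary C10 may be slow, so that β-hydride elimination and protodezincation of the alkyl partner take over. The fallback moves the sp3–sp2 bond formation to the unhindered C12–C13 bond and sets out from 28 and 13. Stille coupling of 28 with tributyl(vinyl)stannane (Pd(PPh3)4, LiCl, THF, 65 °C) should give the diene (4aS,8aS)-1-ethenyl-2,5,5,8a-tetramethyl-7-(phenylsulfonyl)-3,4,4a,5,6,7,8,8a-octahydronaphthalene F2. 9-BBN should hydroborate only its monosubstituted vinyl group to the borane 9-{2-[(4aS,8aS)-2,5,5,8a-tetramethyl-7-(phenylsulfonyl)-3,4,4a,5,6,7,8,8a-octahydronaphthalen-1-yl]ethyl}-9-borabicyclo[3.3.1]nonane F3, used in solution. Alkyne 13 is converted by Zr-catalysed carboalumination and iodinolysis into the vinyl iodide (2S)-2-[(3E)-4-iodo-3-methylbut-3-en-1-yl]-1,1-dimethyl-3-methylidenecyclohexane F4. B-alkyl Suzuki–Miyaura coupling of the borane with the vinyl iodide (PdCl2(dppf), AsPh3, Cs2CO3, DMF/THF/H2O) should return the route at 30.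

Step 6. Hydride may be delivered to the exocyclic allyl terminus, or a palladium hydride may move the double bond into the ring, giving the endocyclic isomer that is hard to separate. The fallback is regiospecific by mechanism and sets out from 10. Rhenium-catalysed 1,3-transposition (Ph3SiOReO3, Et2O, −50 to 0 °C) should give the primary allylic alcohol {(6S)-5,5-dimethyl-6-[4-(trimethylsilyl)but-3-yn-1-yl]cyclohex-1-en-1-yl}methanol F5. Mitsunobu reaction with 2-nitrobenzenesulfonylhydrazide (PPh3, DEAD, THF, −30 °C) should give N-{[(6S)-5,5-dimethyl-6-[4-(trimethylsilyl)but-3-yn-1-yl]cyclohex-1-en-1-yl]methyl}-2-nitrobenzenesulfonohydrazide F6. On warming this loses the sulfinic acid to the allylic diazene {[(6S)-5,5-dimethyl-6-[4-(trimethylsilyl)but-3-yn-1-yl]cyclohex-1-en-1-yl]methyl}diazene F7, whose retro-ene loss of N2 puts hydrogen on the ring carbon and the double bond in the exocyclic position, returning the route at 12.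

**Further compounds**
F1 | step 14 | (5R,6S)-5-(2-bromopropan-2-yl)-2,6-dimethyl-6-[2-(phenylsulfonyl)prop-2-en-1-yl]cyclohex-2-en-1-one | O=C1C(C)=CC[C@@H](C(C)(C)Br)[C@]1(C)CC(=C)S(=O)(=O)c2ccccc2
F2 | step 16 | (4aS,8aS)-1-ethenyl-2,5,5,8a-tetramethyl-7-(phenylsulfonyl)-3,4,4a,5,6,7,8,8a-octahydronaphthalene | C=CC1=C(C)CC[C@H]2C(C)(C)CC(S(=O)(=O)c3ccccc3)C[C@]12C
F3 | step 16 | 9-{2-[(4aS,8aS)-2,5,5,8a-tetramethyl-7-(phenylsulfonyl)-3,4,4a,5,6,7,8,8a-octahydronaphthalen-1-yl]ethyl}-9-borabicyclo[3.3.1]nonane | B1(CCC2=C(C)CC[C@H]3C(C)(C)CC(S(=O)(=O)c4ccccc4)C[C@]23C)C2CCCC1CCC2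
F4 | step 16 | (2S)-2-[(3E)-4-iodo-3-methylbut-3-en-1-yl]-1,1-dimethyl-3-methylidenecyclohexane | C=C1CCCC(C)(C)[C@@H]1CC/C(C)=C/I
F5 | step 6 | {(6S)-5,5-dimethyl-6-[4-(trimethylsilyl)but-3-yn-1-yl]cyclohex-1-en-1-yl}methanol | OCC1=CCCC(C)(C)[C@@H]1CCC#C[Si](C)(C)C
F6 | step 6 | N-{[(6S)-5,5-dimethyl-6-[4-(trimethylsilyl)but-3-yn-1-yl]cyclohex-1-en-1-yl]methyl}-2-nitrobenzenesulfonohydrazide | NN(CC1=CCCC(C)(C)[C@@H]1CCC#C[Si](C)(C)C)S(=O)(=O)c2ccccc2[N+](=O)[O-]
F7 | step 6 | {[(6S)-5,5-dimethyl-6-[4-(trimethylsilyl)but-3-yn-1-yl]cyclohex-1-en-1-yl]methyl}diazene | N=NCC1=CCCC(C)(C)[C@@H]1CCC#C[Si](C)(C)C
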